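## Retrosynthetic overview

1. Numbering: ring C1 (OH), C2 and C4 (OMe), C6 (chain); chain C1' (benzylic) to C21' (CH3). The benzene ring is bought as 2,4-dimethoxyphenol. What remains is a regiospecific C6–C1' bond and an unbranched C21 chain.
2. Enabling feature: the eight contiguous, unsubstituted CH2 groups C2'–C9' match the α-β-β-α–α-β-β-α carbon path of the two thiophene rings of 2,2'-bithiophene. Its two terminal α-C–H bonds (future C2' and C9') are its only acidic sites and, being conjugated, can be lithiated one after the other.
3. Key disconnections, both made in one flask: C9'–C10' (thienyllithium + 1-bromododecane) and C1'–C2' (thienyllithium + aryl aldehyde). C12 + C8 linchpin + ArC1 gives all 21 chain carbons.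
4. C6–C1' comes from Mg-templated ortho-formylation: the OH on C1 directs, and the OMe on C2 blocks the other ortho carbon.
5. Ring order: no ring is built. The benzene ring is kept throughout, and the two thiophene rings are temporary. The C1'–OH is removed by ionic hydrogenation, then both sulfur atoms are excised with Raney nickel.

Key step: step 2

Assumption: 2,4-dimethoxyphenol, 2,2'-bithiophene and 1-bromododecane are taken as catalogue chemicals. The target has no stereocentre.

## Route

Step 1
Reactants: 1 2,4-dimethoxyphenol
Product: 2 2-hydroxy-3,5-dimethoxybenzaldehyde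
Conditions: MgCl2 (anhydrous), Et3N, (CH2O)n, MeCN, reflux; then 1 M HCl
Reagents that add atoms: paraformaldehyde (as formaldehyde), C=O
Why: Casnati–Skattebøl ortho-formylation, in which Mg(II) holds the phenoxide oxygen and formaldehyde together so that the new C–C bond can form only at an ortho carbon (C6 is the only free one, C2 carries OMe), and excess formaldehyde takes up hydride at the benzylic alkoxide stage to give the aldehyde.

Step 2
Reactants: 2 2-hydroxy-3,5-dimethoxybenzaldehyde; 3 2,2'-bithiophene; 4 1-bromododecane
Product: 9 rac-2-[(5'-dodecyl-2,2'-bithiophen-5-yl)(hydroxy)methyl]-4,6-dimethoxyphenol, via 5-lithio-2,2'-bithiophene 5 (not isolated), via 5-dodecyl-2,2'-bithiophene 6 (not isolated), via 5-dodecyl-5'-lithio-2,2'-bithiophene 7 (not isolated), via sodium 2-formyl-4,6-dimethoxyphenolate 8 (not isolated)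
Conditions: 3, n-BuLi (1.0 equiv), THF, −78 to 0 °C; 4, 0 °C to reflux; n-BuLi (1.0 equiv), −78 to 0 °C; 8 (from 2, NaH, THF, 0 °C, second flask), −78 °C to rt; aq NH4Cl
Reagents that add atoms: none
Why: n-BuLi removes one of the two sulfur-acidified α-hydrogens of 3 to give 5, which displaces bromide from 4 by SN2 and so forms C9'–C10'; a second equivalent of n-BuLi then takes the only α-hydrogen left in 6, and 7 adds 1,2 to the formyl group of phenolate 8 to form C1'–C2'. The closest known reaction types are the lithiation–alkylation of thiophenes and oligothiophenes with primary alkyl bromides and the addition of 2-thienyllithium reagents to aromatic aldehydes, here run in sequence in one flask. No ring is closed, and the one new stereocentre (carbinol C1') forms without control as a racemate and is erased in step 3. The step needs mono- before di-lithiation, which the conjugation of the two thiophene rings secures because the first C–Li bond lowers the acidity of the distal α-hydrogen, while the β-hydrogens are far less acidic and stay untouched. It also needs the carbanion to survive the phenol, which is secured by converting 2 into 8 with NaH (hydrogen escapes, no proton source remains), and all n-BuLi is consumed before 8 arrives, so the aryl C–H between the two methoxy groups is never metalated. Three components that are bought or made in one step should thus deliver all 21 chain carbons in their final order in one operation.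

Step 3
Reactants: 9 rac-2-[(5'-dodecyl-2,2'-bithiophen-5-yl)(hydroxy)methyl]-4,6-dimethoxyphenol
Product: 10 2-[(5'-dodecyl-2,2'-bithiophen-5-yl)methyl]-4,6-dimethoxyphenol
Conditions: Et3SiH (3 equiv), CF3CO2H, CH2Cl2, 0 °C; then H2O
Reagents that add atoms: none
Why: Ionic hydrogenation, in which loss of water from the aryl thienyl carbinol gives a cation stabilised by the bithienyl π system and by the ortho hydroxyl (protonated o-quinone methide) that should take hydride from the silane faster than it alkylates another ring because both thiophene α-positions are blocked, which also erases the C1' stereocentre.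

Step 4
Reactants: 10 2-[(5'-dodecyl-2,2'-bithiophen-5-yl)methyl]-4,6-dimethoxyphenol
Product: 11 6-n-heneicosyl-2,4-dimethoxyphenol
Conditions: Raney Ni (W-2, large excess), H2 (1 atm), EtOH–THF, reflux
Reagents that add atoms: none
Why: Raney nickel reductive desulfurisation, the classical conversion of a 2,5-disubstituted thiophene into a butane-1,4-diyl unit, should hydrogenolyse all four C–S bonds and saturate the freed carbons so that the eight ring carbons become C2'–C9', while the benzene ring, the phenol and the aryl methyl ethers are not reduced at this temperature and pressure.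

## Compound list

1 | 2,4-dimethoxyphenol | COc1ccc(O)c(OC)c1 | starting material
2 | 2-hydroxy-3,5-dimethoxybenzaldehyde | O=Cc1cc(OC)cc(OC)c1O | intermediate
3 | 2,2'-bithiophene | c1csc(c1)-c1cccs1 | starting material
4 | 1-bromododecane | CCCCCCCCCCCCBr | starting material
5 | 5-lithio-2,2'-bithiophene | [Li]c1ccc(s1)-c1cccs1 | intermediate
6 | 5-dodecyl-2,2'-bithiophene | CCCCCCCCCCCCc1ccc(s1)-c1cccs1 | intermediate
7 | 5-dodecyl-5'-lithio-2,2'-bithiophene | CCCCCCCCCCCCc1ccc(s1)-c1ccc([Li])s1 | intermediate
8 | sodium 2-formyl-4,6-dimethoxyphenolate | [Na+].[O-]c1c(C=O)cc(OC)cc1OC | intermediate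
9 | rac-2-[(5'-dodecyl-2,2'-bithiophen-5-yl)(hydroxy)methyl]-4,6-dimethoxyphenol (racemic carbinol) | CCCCCCCCCCCCc1ccc(s1)-c1ccc(s1)C(O)c1cc(OC)cc(OC)c1O | intermediate
10 | 2-[(5'-dodecyl-2,2'-bithiophen-5-yl)methyl]-4,6-dimethoxyphenol | CCCCCCCCCCCCc1ccc(s1)-c1ccc(s1)Cc1cc(OC)cc(OC)c1O | intermediate
11 | 6-n-heneicosyl-2,4-dimethoxyphenol | CCCCCCCCCCCCCCCCCCCCCc1cc(OC)cc(OC)c1O | target

## Step count and risks

Total step count: 4. Longest linear sequence: 4 (1 → 2 → 9 → 10 → 11).

**Step 2 (key step).**
- Risk: the lithiation state may scramble between non-, mono- and dilithiated bithiophene. Together with a slow SN2 alkylation, a mixture of thienyllithium species would then meet the aldehyde.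
- Fallback: it sets out from 3 and 4 and comes back at 6. The site is fixed by halogen instead of acidity, and the C9'–C10' bond is made by catalysis. Compound 3 is monobrominated (NBS, DMF, 0 °C) to 5-bromo-2,2'-bithiophene F1. Compound 4 is converted with magnesium (Et2O) into dodecylmagnesium bromide F2. Kumada–Corriu coupling of the two (NiCl2(dppp) cat., Et2O, reflux) should give 6. This time 6 is isolated and purified before it is lithiated to 7 and added to 8 as in step 2.

**Step 4.**
- Risk: C–S hydrogenolysis may stay incomplete, the rings may be partly saturated to thiolanes that resist further cleavage, and the lipophilic phenol may be held on the large nickel surface.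
- Fallback: it sets out from 2 (and 4) and comes back at 11. The sulfur mask is given up for two alkynes, which need only palladium and hydrogen.
  - Compound 2 is O-benzylated (BnBr, K2CO3, DMF) to 2-(benzyloxy)-3,5-dimethoxybenzaldehyde F3.
  - The monolithium acetylide of commercial octa-1,7-diyne (diyne in excess, n-BuLi, THF, −78 °C) adds to it to give rac-1-[2-(benzyloxy)-3,5-dimethoxyphenyl]nona-2,8-diyn-1-ol F4.
  - The alkoxide–acetylide dianion of F4 (2 n-BuLi, THF–DMPU) is C-alkylated with 4. This again makes C9'–C10' and gives rac-1-[2-(benzyloxy)-3,5-dimethoxyphenyl]henicosa-2,8-diyn-1-ol F5.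
  - Hydrogenation (H2, Pd/C, EtOAc–AcOH, trace HClO4) should saturate both alkynes and cleave the benzylic C1'–OH and the O-benzyl bond to give 11.

**Step 1.**
- Risk: the first-formed benzylic alkoxide may react further (diarylmethane formation, methoxymethyl by-products). C–C bond formation may also be sluggish because the C2 methoxy group competes for magnesium.
- Fallback: it sets out from 1 and comes back at 2. The carbon is introduced at the alcohol level on a boron template and oxidised afterwards. Compound 1, phenylboronic acid and paraformaldehyde (cat. propionic acid, toluene, reflux with removal of water) should give 6,8-dimethoxy-2-phenyl-4H-1,3,2-benzodioxaborinine F6. Exchange with propane-1,3-diol releases 2-(hydroxymethyl)-4,6-dimethoxyphenol F7. MnO2 (CH2Cl2, rt) then oxidises the benzylic alcohol to 2.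

## Further compounds

F1 | step 2 | 5-bromo-2,2'-bithiophene | Brc1ccc(s1)-c1cccs1
F2 | step 2 | dodecylmagnesium bromide | CCCCCCCCCCCC[Mg]Br
F3 | step 4 | 2-(benzyloxy)-3,5-dimethoxybenzaldehyde | O=Cc1cc(OC)cc(OC)c1OCc1ccccc1
F4 | step 4 | rac-1-[2-(benzyloxy)-3,5-dimethoxyphenyl]nona-2,8-diyn-1-ol | C#CCCCCC#CC(O)c1cc(OC)cc(OC)c1OCc1ccccc1
F5 | step 4 | rac-1-[2-(benzyloxy)-3,5-dimethoxyphenyl]henicosa-2,8-diyn-1-ol | CCCCCCCCCCCCC#CCCCCC#CC(O)c1cc(OC)cc(OC)c1OCc1ccccc1
F6 | step 1 | 6,8-dimethoxy-2-phenyl-4H-1,3,2-benzodioxaborinine | COc1cc(OC)c2OB(c3ccccc3)OCc2c1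
F7 | step 1 | 2-(hydroxymethyl)-4,6-dimethoxyphenol | OCc1cc(OC)cc(OC)c1O
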